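The slowness of G is what you will watch when you repeat this flask: J stood at 50.0% to the end of the south run, so the excess of J over G grows as G falls.

- south: G 0.75 M; J 0.75 M; E 200 mM (held); D 3.2 mol%; run made earlier
- flask: G 1.5 M; E 200 mM (held); D 3.2 mol%; J 1.5 M; time 5.0 min

south run (percent of the G and J together charged)

| time / min | J / % | G / % | X / % |
|---|---|---|---|
| 0.667 | 50.6 | 43.8 | 6.2 |
| 1.33 | 49.8 | 37.2 | 9.6 |
| 2.00 | 50.5 | 32.3 | 13.1 |
| 2.50 | 49.3 | 29.9 | 15.5 |
| 3.00 | 50.2 | 26.2 | 15.5 |
| 4.00 | 50.0 | 21.4 | 18.2 |

(scatter of a reading: 0.5 percentage points)

1. whether the excess of J over G among what is left of the two reaches 80% by 5.0 min (no / yes)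
2. the highest excess of J over G among what is left of the two up to 5.0 min

- D is single-handed; G and J are mirror images of each other, charged as a racemate, each of them at the stated concentration
- at the start none of E is in solution
- no earlier run changes the charge of D; that part of a forecast is a guess

In the south run G fell in a pseudo-first-order way, from half of the total to 21.4% by 4.00 min, which reads as a rate constant k of 0.212 min⁻¹. Scale k by the concentration of D, which is loading times G charged, and multiply by the time allowed. This gives N = 2.12, the number of e-fold falls of G within the time allowed. With J unchanged, the excess is charge minus rest of G over their sum, so I reckon 78.6%. Reaching 80% takes N = 2.20, and N falls short, so I say no.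

Is one number enough? No earlier run tests whether k follows D. Dissolved E must also keep up: if each G takes one E, the starting draw on E in the asked flask, as a share of the saturation level, is 3.18 min⁻¹, more than the 0.796 min⁻¹ of the south run.

The forecast also says no, with a top of 77%, below my figure, noting that “gas transfer or catalyst saturation could slow the run”.

The flask gives no, with a top of 67.1%.

    L + D + G → D + X (k = 57.2 L² mol⁻² min⁻¹)
    E ⇌ L, rate k2*(csat - [L]) (kL = 8.75 min⁻¹)
    L + D + J → D + Q (k = 0.310 L² mol⁻² min⁻¹)
    X ⇌ Q (k = 0.376 min⁻¹)
    2 D ⇌ Z (K = 9.32 L mol⁻¹, k = 3.44 L mol⁻¹ min⁻¹)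

With 19% of its G left at 5.00 min, this flask reached N = 1.64, less than reckoned, while the neighbour with 1.3 mol% of D, reckoned at 0.862, reached 0.831 and topped at 39.1%. In this flask half of the making of X up to 5.00 min was done by 1.58 min, while dissolved reagent L went from 0.145 M at 0.500 min to 0.174 M at 2.50 min and D, in percent of its charge, went from 87.0% at 0.500 min to 68.2% at 2.50 min, with its form Z then at 31.8%, and by 5.00 min the other product Q stood at 17.1% beside X at 23.6%.

(All runs were computed with made-up constants; the scatter is artificial.)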